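**Retrosynthetic overview**
- Ester last: Mitsunobu union of (Z)-p-coumaric acid with the C-6' carbinol, with inversion; L-lactate supplies C-5' to C-7'.
- Cyclopropane (second ring, formed last): the C-4' enol(ate) of the C-5' ketone attacks C-2' of a 1',2'-epoxide (3-exo-tet), as in the presumed biogenesis from a side-chain epoxide. It is run as an iodide-relayed double inversion on the trans-epoxy ketone, which unveils 1'-OH and sets C-2' and C-4'.
- Epoxide from the E-olefin by catalyst-controlled dioxirane epoxidation (sets C-1' and C-2').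
- Dihydropyranone (first ring): polyketide-like vinylogous aldol of an enal with a but-3-enoate, then lactonization of the Z-δ-hydroxy enoate (sets C-6).
- Enal from ethyl (S)-lactate, but-3-enylmagnesium bromide and crotonaldehyde.

Assumption: locants are pyranone C-2 to C-6 and side chain C-1' (carbinol), C-2'/C-4' (cyclopropane CH), C-3' (cyclopropane CH2), C-5' (ketone), C-6' (ester carbinol), C-7' (methyl), so the target is (6R,1'S,2'S,4'S,6'R) with a Z ester; the ligand antipode written in step 4 is taken as the one that gives the 6R lactone, and the other antipode is used if a test run shows the opposite sense.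

**Step 1**
Reactants: 1 ethyl (2S)-2-hydroxypropanoate (ethyl L-lactate)
Product: 2 ethyl (2S)-2-[(tert-butyldimethylsilyl)oxy]propanoate
Conditions: TBSCl, imidazole, DMF, 0 °C → rt
Reagents that add atoms: tert-butyldimethylsilyl chloride, CC(C)(C)[Si](C)(C)Cl
Why: Imidazole-promoted silyl ether formation on the secondary alcohol; the lactate stereocentre is not touched.

**Step 2**
Reactants: 2 ethyl (2S)-2-[(tert-butyldimethylsilyl)oxy]propanoate; 3 but-3-en-1-ylmagnesium bromide
Product: 5 (2S)-2-[(tert-butyldimethylsilyl)oxy]hept-6-en-3-one, via Weinreb amide 4 (not isolated)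
Conditions: MeNH(OMe)·HCl, i-PrMgCl, THF, −20 °C; then 3, −20 → 0 °C; aq. NH4Cl
Reagents that add atoms: N,O-dimethylhydroxylamine hydrochloride, CNOC.Cl (its atoms are carried only in 4 and are lost again)
Why: One-pot Weinreb ketone synthesis: magnesium amide aminolysis of the ester gives the N-methoxy-N-methyl amide, whose chelated tetrahedral adduct with the Grignard reagent stops at the ketone without epimerizing the α-silyloxy centre.

**Step 3**
Reactants: 5 (2S)-2-[(tert-butyldimethylsilyl)oxy]hept-6-en-3-one; 6 (E)-but-2-enal (crotonaldehyde)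
Product: 7 (2E,7S)-7-[(tert-butyldimethylsilyl)oxy]-6-oxooct-2-enal
Conditions: second-generation Hoveyda–Grubbs catalyst RuCl2(H2IMes)(=CH-C6H4-2-O-i-Pr) (3 mol%), CH2Cl2, 40 °C
Reagents that add atoms: none
Why: Olefin cross-metathesis of a terminal alkene with an electron-poor partner gives the E-enal under thermodynamic control.

**Step 4**
Reactants: 7 (2E,7S)-7-[(tert-butyldimethylsilyl)oxy]-6-oxooct-2-enal; 8 methyl but-3-enoate
Product: 10 (6R)-6-[(1E,6S)-6-[(tert-butyldimethylsilyl)oxy]-5-oxohept-1-en-1-yl]-5,6-dihydro-2H-pyran-2-one, via hydroxy enoate 9 (not isolated)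
Conditions: [Cu(MeCN)4]PF6 (5 mol%), (R)-DTBM-SEGPHOS (6 mol%), Et3N (10 mol%), THF, −20 °C → rt
Reagents that add atoms: none
Why: Direct catalytic asymmetric vinylogous aldol reaction: the monovalent copper–bisphosphine/amine pair soft-enolizes the β,γ-unsaturated ester to an s-cis dienolate that attacks the aldehyde through its γ-carbon on the ligand-controlled face (sets C-6 as R), and the Z-configured δ-alkoxy enoate lactonizes at once, as a cis-enoyl δ-hydroxy polyketide does on release.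

**Step 5**
Reactants: 10 (6R)-6-[(1E,6S)-6-[(tert-butyldimethylsilyl)oxy]-5-oxohept-1-en-1-yl]-5,6-dihydro-2H-pyran-2-one
Product: 11 (6R)-6-[(2S,3R)-3-[(4S)-4-[(tert-butyldimethylsilyl)oxy]-3-oxopentyl]oxiran-2-yl]-5,6-dihydro-2H-pyran-2-one
Conditions: Shi ketone (D-fructose-derived, 30 mol%), Oxone (2KHSO5·KHSO4·K2SO4), K2CO3, n-Bu4NHSO4, MeCN/dimethoxymethane/aq. Na2B4O7 buffer (pH ca. 10), 0 °C
Reagents that add atoms: potassium peroxymonosulfate (KHSO5, from Oxone), [K+].[O-]S(=O)(=O)OO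
Why: Shi asymmetric epoxidation: the chiral dioxirane adds to the trans-disubstituted olefin through a spiro transition state under catalyst control (sets C-1' as S and C-2' as R, the "R,R-type" face); the conjugated lactone olefin is too electron-poor to react.

**Step 6**
Reactants: 11 (6R)-6-[(2S,3R)-3-[(4S)-4-[(tert-butyldimethylsilyl)oxy]-3-oxopentyl]oxiran-2-yl]-5,6-dihydro-2H-pyran-2-one
Product: 13 (6R)-6-[(S)-[(1S,2S)-2-[(2S)-2-[(tert-butyldimethylsilyl)oxy]propanoyl]cyclopropyl](hydroxy)methyl]-5,6-dihydro-2H-pyran-2-one, via iodohydrin 12 (not isolated)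
Conditions: MgI2 (2.5 equiv), toluene/Et2O, −40 → 0 °C; then i-Pr2NEt (3 equiv), 0 °C → rt; aq. NH4Cl
Reagents that add atoms: magnesium iodide, [Mg+2].[I-].[I-] (the iodine is carried only in 12 and is lost again)
Why: Proposed new method: MgI2 opens the epoxide by SN2 at C-2' (the carbon remote from the electron-withdrawing C-6 acyloxy group) with inversion to give the anti iodohydrin as its magnesium alkoxide, which does not re-close; magnesium chelation of the α-silyloxy ketone then allows soft enolization by the amine towards C-4', and the enolate carbon displaces iodide in a 3-exo-tet SN2 with a second inversion, so C-2' ends with net retention (S, syn to the untouched 1'S hydroxyl) and C-4' is set trans (S) because the acyl group avoids the C-1' substituent in the ring-closing transition state; the closest known reactions are the base-mediated 3-exo-tet closure of γ,δ-epoxy ketones and γ-halo ketones to cyclopropyl ketones, MgI2 opening of epoxides to iodohydrins and MgI2/amine soft enolization of ketones.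

**Step 7**
Reactants: 13 (6R)-6-[(S)-[(1S,2S)-2-[(2S)-2-[(tert-butyldimethylsilyl)oxy]propanoyl]cyclopropyl](hydroxy)methyl]-5,6-dihydro-2H-pyran-2-one
Product: 14 (6R)-6-[(S)-hydroxy[(1S,2S)-2-[(2S)-2-hydroxypropanoyl]cyclopropyl]methyl]-5,6-dihydro-2H-pyran-2-one
Conditions: HF·pyridine, pyridine, THF, 0 °C → rt
Reagents that add atoms: none
Why: Buffered fluoride desilylation frees the C-6' hydroxyl without touching the lactone, the cyclopropyl carbinol or any stereocentre.

**Step 8**
Reactants: 15 (E)-3-(4-hydroxyphenyl)prop-2-enoic acid ((E)-p-coumaric acid)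
Product: 16 (Z)-3-(4-hydroxyphenyl)prop-2-enoic acid ((Z)-p-coumaric acid)
Conditions: hν (300–350 nm), MeOH, rt; Z isomer separated by chromatography in the dark, E isomer recycled
Reagents that add atoms: none
Why: Direct E→Z photoisomerization of a cinnamic acid to a photostationary mixture from which the Z acid is isolated.

**Step 9**
Reactants: 14 (6R)-6-[(S)-hydroxy[(1S,2S)-2-[(2S)-2-hydroxypropanoyl]cyclopropyl]methyl]-5,6-dihydro-2H-pyran-2-one; 16 (Z)-3-(4-hydroxyphenyl)prop-2-enoic acid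
Product: 17 (2R)-1-[(1S,2S)-2-[(S)-hydroxy[(2R)-6-oxo-3,6-dihydro-2H-pyran-2-yl]methyl]cyclopropyl]-1-oxopropan-2-yl (2Z)-3-(4-hydroxyphenyl)prop-2-enoate (target)
Conditions: PPh3, DIAD, THF, 0 °C → rt, dark (1.3 equiv of 16)
Reagents that add atoms: none
Why: Mitsunobu esterification: the carboxylate (far more acidic than the phenol) displaces the oxyphosphonium of the unhindered, carbonyl-activated C-6' carbinol by SN2 with inversion (S → R), the acid is never activated as an acyl donor so the Z-olefin is kept, and the doubly branched C-1' carbinol reacts much more slowly.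

**Compound list**
1 | ethyl (2S)-2-hydroxypropanoate | C[C@H](O)C(=O)OCC | starting material
2 | ethyl (2S)-2-[(tert-butyldimethylsilyl)oxy]propanoate | C[C@H](O[Si](C)(C)C(C)(C)C)C(=O)OCC | intermediate
3 | but-3-en-1-ylmagnesium bromide | C=CCC[Mg]Br | starting material
4 | (2S)-2-[(tert-butyldimethylsilyl)oxy]-N-methoxy-N-methylpropanamide (not isolated) | C[C@H](O[Si](C)(C)C(C)(C)C)C(=O)N(C)OC | intermediate
5 | (2S)-2-[(tert-butyldimethylsilyl)oxy]hept-6-en-3-one | C[C@H](O[Si](C)(C)C(C)(C)C)C(=O)CCC=C | intermediate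
6 | (E)-but-2-enal | C/C=C/C=O | starting material
7 | (2E,7S)-7-[(tert-butyldimethylsilyl)oxy]-6-oxooct-2-enal | C[C@H](O[Si](C)(C)C(C)(C)C)C(=O)CC/C=C/C=O | intermediate
8 | methyl but-3-enoate | C=CCC(=O)OC | starting material
9 | methyl (2Z,5R,6E,11S)-11-[(tert-butyldimethylsilyl)oxy]-5-hydroxy-10-oxododeca-2,6-dienoate (as its alkoxide, not isolated) | C[C@H](O[Si](C)(C)C(C)(C)C)C(=O)CC/C=C/[C@H](O)C/C=C\C(=O)OC | intermediate
10 | (6R)-6-[(1E,6S)-6-[(tert-butyldimethylsilyl)oxy]-5-oxohept-1-en-1-yl]-5,6-dihydro-2H-pyran-2-one | C[C@H](O[Si](C)(C)C(C)(C)C)C(=O)CC/C=C/[C@H]1CC=CC(=O)O1 | intermediate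
11 | (6R)-6-[(2S,3R)-3-[(4S)-4-[(tert-butyldimethylsilyl)oxy]-3-oxopentyl]oxiran-2-yl]-5,6-dihydro-2H-pyran-2-one | C[C@H](O[Si](C)(C)C(C)(C)C)C(=O)CC[C@H]1O[C@@H]1[C@H]2CC=CC(=O)O2 | intermediate
12 | (6R)-6-[(1R,2S,6S)-6-[(tert-butyldimethylsilyl)oxy]-1-hydroxy-2-iodo-5-oxoheptyl]-5,6-dihydro-2H-pyran-2-one (present as its magnesium alkoxide, not isolated) | C[C@H](O[Si](C)(C)C(C)(C)C)C(=O)CC[C@H](I)[C@H](O)[C@H]1CC=CC(=O)O1 | intermediate
13 | (6R)-6-[(S)-[(1S,2S)-2-[(2S)-2-[(tert-butyldimethylsilyl)oxy]propanoyl]cyclopropyl](hydroxy)methyl]-5,6-dihydro-2H-pyran-2-one | C[C@H](O[Si](C)(C)C(C)(C)C)C(=O)[C@H]1C[C@@H]1[C@H](O)[C@H]2CC=CC(=O)O2 | intermediate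
14 | (6R)-6-[(S)-hydroxy[(1S,2S)-2-[(2S)-2-hydroxypropanoyl]cyclopropyl]methyl]-5,6-dihydro-2H-pyran-2-one | C[C@H](O)C(=O)[C@H]1C[C@@H]1[C@H](O)[C@H]2CC=CC(=O)O2 | intermediate
15 | (E)-3-(4-hydroxyphenyl)prop-2-enoic acid | OC(=O)/C=C/c1ccc(O)cc1 | starting material
16 | (Z)-3-(4-hydroxyphenyl)prop-2-enoic acid | OC(=O)/C=C\c1ccc(O)cc1 | intermediate
17 | (2R)-1-[(1S,2S)-2-[(S)-hydroxy[(2R)-6-oxo-3,6-dihydro-2H-pyran-2-yl]methyl]cyclopropyl]-1-oxopropan-2-yl (2Z)-3-(4-hydroxyphenyl)prop-2-enoate | C[C@@H](OC(=O)/C=C\c1ccc(O)cc1)C(=O)[C@H]1C[C@@H]1[C@H](O)[C@H]2CC=CC(=O)O2 | target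

**Step count and risks**
Total step count: 9. Longest linear sequence: 8 (steps 1–7 and 9; step 8 is a one-step side branch).

The three steps most likely to fail are steps 4, 6 and 9.

Step 4 may suffer from α- instead of γ-attack, imperfect enantiocontrol on this enal, or competing enolization of the ketone in 7. The fallback sets out from 7 and returns at 10. A Lewis-base-catalysed enantioselective vinylogous Mukaiyama aldol addition of the trimethylsilyl dienol ether of methyl crotonate to 7 (SiCl4, chiral bisphosphoramide, i-Pr2NEt, CH2Cl2, −78 °C) gives methyl (2E,5R,6E,11S)-11-[(tert-butyldimethylsilyl)oxy]-5-hydroxy-10-oxododeca-2,6-dienoate F1. Irradiation (300 nm, MeCN, trace PPTS) isomerizes the E-enoate to the Z-enoate, which lactonizes as it forms and so drains the photoequilibrium to 10.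

Step 6 may fail through direct enolate attack on the Lewis-acid-activated epoxide (which would give the 2',4'-epimeric cyclopropane), through participation of the ketone oxygen in the epoxide opening, or because the amine is too weak a base. The fallback sets out from 11 and returns at 13, and runs the relay stepwise with the oxygen capped. MgI2 (Et2O/toluene, −40 °C) and a cold aqueous quench give the iodohydrin 12, now isolated. Et3SiOTf/2,6-lutidine (CH2Cl2, −78 °C) gives (6R)-6-[(1R,2S,6S)-6-[(tert-butyldimethylsilyl)oxy]-2-iodo-5-oxo-1-[(triethylsilyl)oxy]heptyl]-5,6-dihydro-2H-pyran-2-one F2. LiN(SiMe3)2 (THF, −78 °C) closes the ring by kinetic enolate alkylation to (6R)-6-[(S)-[(1S,2S)-2-[(2S)-2-[(tert-butyldimethylsilyl)oxy]propanoyl]cyclopropyl][(triethylsilyl)oxy]methyl]-5,6-dihydro-2H-pyran-2-one F3. AcOH/THF/H2O at rt then removes only the triethylsilyl group and gives 13.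

Step 9 may fail on site selectivity between the two secondary hydroxyls of 14 or on partial loss of the Z geometry. The fallback sets out from 13 and returns at 17. i-Pr3SiOTf/2,6-lutidine silylates the C-1' hydroxyl to give (6R)-6-[(S)-[(1S,2S)-2-[(2S)-2-[(tert-butyldimethylsilyl)oxy]propanoyl]cyclopropyl][(triisopropylsilyl)oxy]methyl]-5,6-dihydro-2H-pyran-2-one F4. Buffered HF·pyridine at 0 °C removes only the less hindered tert-butyldimethylsilyl group and gives (6R)-6-[(S)-[(1S,2S)-2-[(2S)-2-hydroxypropanoyl]cyclopropyl][(triisopropylsilyl)oxy]methyl]-5,6-dihydro-2H-pyran-2-one F5. Mitsunobu esterification with 16 (PPh3, DIAD, THF, 0 °C) now meets a single free hydroxyl and gives (2R)-1-oxo-1-[(1S,2S)-2-[(S)-[(2R)-6-oxo-3,6-dihydro-2H-pyran-2-yl][(triisopropylsilyl)oxy]methyl]cyclopropyl]propan-2-yl (2Z)-3-(4-hydroxyphenyl)prop-2-enoate F6. HF·pyridine at rt then removes the triisopropylsilyl group and gives 17.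

**Further compounds**
F1 | step 4 | methyl (2E,5R,6E,11S)-11-[(tert-butyldimethylsilyl)oxy]-5-hydroxy-10-oxododeca-2,6-dienoate | C[C@H](O[Si](C)(C)C(C)(C)C)C(=O)CC/C=C/[C@H](O)C/C=C/C(=O)OC
F2 | step 6 | (6R)-6-[(1R,2S,6S)-6-[(tert-butyldimethylsilyl)oxy]-2-iodo-5-oxo-1-[(triethylsilyl)oxy]heptyl]-5,6-dihydro-2H-pyran-2-one | C[C@H](O[Si](C)(C)C(C)(C)C)C(=O)CC[C@H](I)[C@H](O[Si](CC)(CC)CC)[C@H]1CC=CC(=O)O1
F3 | step 6 | (6R)-6-[(S)-[(1S,2S)-2-[(2S)-2-[(tert-butyldimethylsilyl)oxy]propanoyl]cyclopropyl][(triethylsilyl)oxy]methyl]-5,6-dihydro-2H-pyran-2-one | C[C@H](O[Si](C)(C)C(C)(C)C)C(=O)[C@H]1C[C@@H]1[C@H](O[Si](CC)(CC)CC)[C@H]2CC=CC(=O)O2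
F4 | step 9 | (6R)-6-[(S)-[(1S,2S)-2-[(2S)-2-[(tert-butyldimethylsilyl)oxy]propanoyl]cyclopropyl][(triisopropylsilyl)oxy]methyl]-5,6-dihydro-2H-pyran-2-one | C[C@H](O[Si](C)(C)C(C)(C)C)C(=O)[C@H]1C[C@@H]1[C@H](O[Si](C(C)C)(C(C)C)C(C)C)[C@H]2CC=CC(=O)O2
F5 | step 9 | (6R)-6-[(S)-[(1S,2S)-2-[(2S)-2-hydroxypropanoyl]cyclopropyl][(triisopropylsilyl)oxy]methyl]-5,6-dihydro-2H-pyran-2-one | C[C@H](O)C(=O)[C@H]1C[C@@H]1[C@H](O[Si](C(C)C)(C(C)C)C(C)C)[C@H]2CC=CC(=O)O2
F6 | step 9 | (2R)-1-oxo-1-[(1S,2S)-2-[(S)-[(2R)-6-oxo-3,6-dihydro-2H-pyran-2-yl][(triisopropylsilyl)oxy]methyl]cyclopropyl]propan-2-yl (2Z)-3-(4-hydroxyphenyl)prop-2-enoate | C[C@@H](OC(=O)/C=C\c1ccc(O)cc1)C(=O)[C@H]1C[C@@H]1[C@H](O[Si](C(C)C)(C(C)C)C(C)C)[C@H]2CC=CC(=O)O2
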